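The earlier runs and the new flask were computed for substances that don't exist.

The cedar and larch runs start with equal charges of starting material and reagent and differ in catalyst. A given fraction of the starting material turned can therefore be treated as one stage of the same curve, reached sooner in the larch run, and what is worth reading is the ratio of the two times to that stage.

| flask | starting material | reagent | catalyst | time |
|---|---|---|---|---|
| cedar | 200 mM | 600 mM | 1.00 mM |  |
| larch | 200 mM | 600 mM | 1.50 mM |  |
| oak | 200 mM | 900 mM | 1.00 mM |  |
| alder | 300 mM | 600 mM | 1.00 mM |  |
| elm | 200 mM | 600 mM | 2.10 mM | 7.8 min |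

| cedar run: time / min | cedar run: [target] / mM | larch run: time / min | larch run: [target] / mM | oak run: time / min | oak run: [target] / mM | alder run: time / min | alder run: [target] / mM |
|---|---|---|---|---|---|---|---|
| 1.1 | 14.4 | 1.1 | 21.9 | 1.1 | 22.6 | 1.1 | 16.3 |
| 2.2 | 29.4 | 2.2 | 42.3 | 2.2 | 44.5 | 2.2 | 33.0 |
| 3.3 | 43.2 | 3.3 | 60.7 | 3.3 | 64.4 | 3.3 | 48.8 |
| 4.5 | 58.8 | 4.5 | 80.3 | 4.5 | 86.0 | 4.5 | 64.5 |
| 5.6 | 71.7 | 5.6 | 97.7 | 5.6 | 103.5 | 5.6 | 77.9 |
| 6.7 | 82.6 | 6.7 | 111.2 | 6.7 | 120.8 | 6.7 | 93.1 |
| 7.8 | 94.8 | 7.8 | 126.2 | 7.8 | 136.9 | 7.8 | 104.7 |

(readings scatter by 0.6 mM)

1. reaction order in [reagent] at the outset, round the charge of the cedar run, defined at two percent of the starting material turned into target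
2. reaction order in [starting material] at the outset, round the charge of the cedar run, defined at two percent of the starting material turned into target (one fixed amount of target, the same in the runs compared)
3. target in the elm run at 7.8 min, as a share of the starting material charged

- Overall: starting material + reagent -> target, with catalyst as catalyst.
- Constant volume, constant temperature.
- What is held in complexes is read along with the free species.
- An order is taken over about fifteen percent of the charge, up and down.

The larch run has turned 48.9% of its charge at 5.6 min. The cedar run stands at 47.4% at 7.8 min and is then gaining 0.0555 /min, so it reaches the larch fraction at about 8.06 min. The clocks thus differ by a ratio of 1.44. The catalyst exponent, the power to which a ratio of catalyst charges is raised to give the ratio of clocks, is then 0.899.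

By this exponent, 7.8 min in the elm run matches 10.6 min in the larch run, past its last reading of 63.1%. The larch rate, as a fraction of the charge, goes from 0.0920 /min over the first 3.3 min to 0.0695 /min between 4.5 min and 7.8 min. That is a loss of 0.0615 /min per unit of fraction turned. Carried on as a straight line, this leaves 0.0625 /min at the last reading, and the remaining stretch brings this reckoning to 78.8%.

The weak link is the exponent, which rests on one pair of times. An earlier pair serves as well: the larch run has 30.3% at 3.3 min, and the cedar run reaches that fraction at about 4.66 min. The ratio is 1.41 and the exponent 0.852, a little lower. With it, the elm run matches 10.4 min of larch time, and this reckoning settles on 78.0%.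

The forecast gave 1.1 (0.95 to 1.25) for the reagent order, 0.3 (0.17 to 0.45) for the starting-material order, and 78% (73% to 81%) for the elm run, on the ground that “Larch overlays cedar on a stretched time axis with a factor of about 1.44”.

The flask gives 1.0, 0.22 and 76.8%. The forecast's order in starting material stands above the flask's.

    catalyst + starting material ⇌ catalyst-substrate complex, settled at all times (74.80 /M)
    catalyst-substrate complex + reagent → target + catalyst + by-product (35.52 /M/min)
    2 catalyst ⇌ resting dimer, settled at all times (757.0 /M)
    2 starting material ⇌ idle substrate dimer, settled at all times (59.50 /M)

With the exponent 0.899, 7.8 min in the elm run is reckoned as 15.2 min of cedar time, and at 7.8 min the elm run holds 76.8% of its charge as target. In the larch run, the simulated time to half of the charge, 5.79 min, becomes 8.33 min of cedar time, and the cedar run's simulated time to that mark is 8.28 min. The elm run stands where it does because catalyst joins into resting dimer and starting material into idle substrate dimer. Without the idle substrate dimer the same elm run gives 97.0%, and without the resting dimer 90.4%.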